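**Assumption:** (R)-(+)-α-ionone (natural/fermentation grade, ≥98% ee), (R)-5-oxotetrahydrofuran-2-carboxylic acid (the deamination product of D-glutamic acid) and 2,7-dimethylocta-2,4,6-trienedial are bought; primed locants follow carotenoid numbering.

## Retrosynthetic overview

1. Target = (2'S,6R)-1',2'-epoxy-1',2'-dihydro-ε,ψ-carotene; the oxirane is closed last from the (2'R)-1',2'-diol by mesylate/alkoxide SN2 (inversion).
2. C40 diol = C25 ε-apo-aldehyde + ψ-C15 phosphonium salt (Wittig, C11'=C12'); C25 aldehyde = ε-C15 phosphonium salt from (R)-α-ionone + C10 dialdehyde (Wittig, C11=C12).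
3. ψ-C15 salt ← vinyl carbinol ← C13 dienone; its C7'–C8' bond is made by the key step, a propargyl Claisen ([3,3], Saucy–Marbet) with 2-methoxypropene, followed by allene → dienone isomerisation.
4. The tertiary propargylic alcohol comes from the D-glutamic-acid lactone: C2' is bought, C1' gem-dimethyl by Grignard, C5' by MeLi/ethynyl addition to the lactone.
5. Ring order: cyclohexene ring bought intact in (R)-α-ionone (C6 bought); a transient dioxolane forms in step 4 and is removed in step 6; the oxirane forms last (step 11).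

## Route

**Step 1**
Reactants: 1 (R)-5-oxotetrahydrofuran-2-carboxylic acid
Product: 2 ethyl (2R)-5-oxooxolane-2-carboxylate
Conditions: EtOH (5 equiv), TsOH·H2O (2 mol%), toluene, reflux, Dean–Stark, 6 h; distil
Reagents that add atoms: ethanol CCO
Why: Fischer esterification in which any ring-opened hydroxy diester relactonises on distillation and the stereocentre is not touched.

**Step 2**
Reactants: 2 ethyl (2R)-5-oxooxolane-2-carboxylate
Product: 3 (5R)-5-(2-hydroxypropan-2-yl)oxolan-2-one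
Conditions: MeMgBr (2.2 equiv), THF, −78 → −40 °C, 2 h; aq NH4Cl
Reagents that add atoms: methylmagnesium bromide C[Mg]Br
Why: Grignard double addition to the ester only, because the α-acyloxy ester and the acetyl ketone formed from it are far more electrophilic than the γ-lactone at −78 °C, where addition also outruns enolisation so C2' keeps its configuration.

**Step 3**
Reactants: 3 (5R)-5-(2-hydroxypropan-2-yl)oxolan-2-one
Product: 5 (3RS,6R)-3,7-dimethyloct-1-yne-3,6,7-triol, via (5R)-5,6-dihydroxy-6-methylheptan-2-one 4 (not isolated)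
Conditions: MeLi (2.05 equiv), THF, −78 °C, 1 h; then HC≡CMgBr (2.5 equiv, 0.5 M in THF), −78 °C → rt, 6 h; aq NH4Cl; continuous extraction (EtOAc)
Reagents that add atoms: methyllithium [Li]C; ethynylmagnesium bromide C#C[Mg]Br
Why: Mono-addition of MeLi to the lactone gives a lithium hemiketalate that is stable at −78 °C and opens on warming to the keto alkoxide, which is trapped by acetylide 1,2-addition; 4 is kept in the flask because the free dihydroxy ketone closes to a bicyclic ketal, and the new C3 centre is unselective and destroyed in step 4.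

**Step 4**
Reactants: 5 (3RS,6R)-3,7-dimethyloct-1-yne-3,6,7-triol
Product: 9 (3E,5E)-6-methyl-8-[(4R)-2,2,5,5-tetramethyl-1,3-dioxolan-4-yl]octa-3,5-dien-2-one, via acetonide ynol 6 (not isolated), via propargyl isopropenyl ether 7 (not isolated), via allenyl ketone 8 (not isolated)
Conditions: 2-methoxypropene (8 equiv), TsOH·H2O (0.5 mol%), hydroquinone (trace), sealed tube, rt 1 h then 100 °C, 16 h; cool; then 30% aq NaOH (0.1 equiv), MeOH, 0 → 10 °C, 1 h; chromatography (AgNO3-impregnated SiO2 if needed) to remove the 5Z isomer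
Reagents that add atoms: 2-methoxypropene COC(C)=C
Why: Acid-catalysed ketal exchange protects the 1,2-diol in situ and makes the isopropenyl ether of the tertiary propargylic alcohol, whose propargyl Claisen (Saucy–Marbet) [3,3]-sigmatropic rearrangement forms the C7'–C8' bond; base then brings the allene into conjugation (3E thermodynamic, 5E/5Z expected about 3:2, 5E isolated) and the dioxolane stereocentre is untouched.

**Step 5**
Reactants: 9 (3E,5E)-6-methyl-8-[(4R)-2,2,5,5-tetramethyl-1,3-dioxolan-4-yl]octa-3,5-dien-2-one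
Product: 10 (3RS,4E,6E)-3,7-dimethyl-9-[(4R)-2,2,5,5-tetramethyl-1,3-dioxolan-4-yl]nona-1,4,6-trien-3-ol
Conditions: CH2=CHMgBr (1.3 equiv), THF, −30 → 0 °C, 1 h; aq NH4Cl
Reagents that add atoms: vinylmagnesium bromide C=C[Mg]Br
Why: Grignard 1,2-addition to the dienone (as in the industrial vinyl-pseudoionol synthesis); the new carbinol centre is unselective and lost in step 6.

**Step 6**
Reactants: 10 (3RS,4E,6E)-3,7-dimethyl-9-[(4R)-2,2,5,5-tetramethyl-1,3-dioxolan-4-yl]nona-1,4,6-trien-3-ol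
Product: 12 [(2E,4E,6E,10R)-10,11-dihydroxy-3,7,11-trimethyldodeca-2,4,6-trien-1-yl]triphenylphosphonium bromide, via acetonide phosphonium bromide 11 (not isolated)
Conditions: PPh3·HBr (1.05 equiv), CH2Cl2, 0 °C → rt, 12 h; evaporate; then MeOH–H2O 9:1, 48% aq HBr (0.2 equiv), 35 °C, 3 h; evaporate, triturate (EtOAc/Et2O)
Reagents that add atoms: triphenylphosphine hydrobromide [Br-].[PH+](c1ccccc1)(c1ccccc1)c1ccccc1
Why: SN1' allylic transposition in which the ionised bis-allylic carbinol is captured by PPh3 at the unhindered terminus to give the conjugated trienyl salt (mainly 2E); acetal hydrolysis is run only afterwards so that no free hydroxyl can trap the cation, and C2' is not involved.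

**Step 7**
Reactants: 13 (R)-α-ionone, (3E)-4-[(1R)-2,6,6-trimethylcyclohex-2-en-1-yl]but-3-en-2-one
Product: 14 (3RS,4E)-3-methyl-5-[(1R)-2,6,6-trimethylcyclohex-2-en-1-yl]penta-1,4-dien-3-ol
Conditions: CH2=CHMgBr (1.3 equiv), THF, −20 → 0 °C, 1 h; aq NH4Cl
Reagents that add atoms: vinylmagnesium bromide C=C[Mg]Br
Why: Grignard 1,2-addition to the enone at low temperature, where γ-deprotonation at C6 does not compete, so the bought C6 centre is retained.

**Step 8**
Reactants: 14 (3RS,4E)-3-methyl-5-[(1R)-2,6,6-trimethylcyclohex-2-en-1-yl]penta-1,4-dien-3-ol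
Product: 15 [(2E,4E)-3-methyl-5-[(1R)-2,6,6-trimethylcyclohex-2-en-1-yl]penta-2,4-dien-1-yl]triphenylphosphonium bromide
Conditions: PPh3·HBr (1.05 equiv), MeOH, 0 °C → rt, 16 h; evaporate, crystallise (EtOAc)
Reagents that add atoms: triphenylphosphine hydrobromide [Br-].[PH+](c1ccccc1)(c1ccccc1)c1ccccc1
Why: SN1' phosphonium salt formation with allylic transposition, the standard entry to ε-end C15 Wittig salts, which leaves C6 intact under these mild conditions.

**Step 9**
Reactants: 15 [(2E,4E)-3-methyl-5-[(1R)-2,6,6-trimethylcyclohex-2-en-1-yl]penta-2,4-dien-1-yl]triphenylphosphonium bromide; 16 (2E,4E,6E)-2,7-dimethylocta-2,4,6-trienedial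
Product: 17 (2E,4E,6E,8E,10E,12E)-2,7,11-trimethyl-13-[(1R)-2,6,6-trimethylcyclohex-2-en-1-yl]trideca-2,4,6,8,10,12-hexaenal
Conditions: 16 (2.5 equiv), NaOMe (1.1 equiv), CH2Cl2–MeOH, −10 °C → rt, 15 added slowly; then heptane, reflux, 1 h (Z → E); chromatography, excess 16 recovered
Reagents that add atoms: none
Why: Wittig olefination that stops at mono-condensation because the dialdehyde is in excess and the remaining formyl group of 17 is deactivated by the longer polyene; the hindered 11Z isomer equilibrates thermally to E.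

**Step 10**
Reactants: 17 (2E,4E,6E,8E,10E,12E)-2,7,11-trimethyl-13-[(1R)-2,6,6-trimethylcyclohex-2-en-1-yl]trideca-2,4,6,8,10,12-hexaenal; 12 [(2E,4E,6E,10R)-10,11-dihydroxy-3,7,11-trimethyldodeca-2,4,6-trien-1-yl]triphenylphosphonium bromide
Product: 18 (2'R,6R)-1',2'-dihydro-ε,ψ-carotene-1',2'-diol
Conditions: 12 (1.2 equiv), NaOMe (1.4 equiv), MeOH–CH2Cl2, 0 °C → rt, 4 h; then EtOAc, reflux, 2 h, N2, dark (Z → E); crystallise
Reagents that add atoms: none
Why: Wittig olefination tolerant of free hydroxyl groups joins C11' to C12'; heating converts the hindered 11'Z and any 9'Z material to the all-E polyene, and both stereocentres are remote from the reaction.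

**Step 11**
Reactants: 18 (2'R,6R)-1',2'-dihydro-ε,ψ-carotene-1',2'-diol
Product: 20 (2'S,6R)-1',2'-epoxy-1',2'-dihydro-ε,ψ-carotene, via hydroxy mesylate 19 (not isolated)
Conditions: MsCl (1.3 equiv), pyridine, CH2Cl2, −10 → 0 °C, 2 h; then K2CO3 (4 equiv), MeOH, 0 °C → rt, 3 h; N2, dark; crystallise
Reagents that add atoms: none
Why: Selective sulfonylation of the secondary hydroxyl followed by intramolecular Williamson (SN2) closure by the tertiary alkoxide, which inverts C2' and turns the bought (2'R) centre into the required (2'S) oxirane.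

## Compound list

1 | (R)-5-oxotetrahydrofuran-2-carboxylic acid | OC(=O)[C@H]1CCC(=O)O1 | starting material
2 | ethyl (2R)-5-oxooxolane-2-carboxylate | CCOC(=O)[C@H]1CCC(=O)O1 | intermediate
3 | (5R)-5-(2-hydroxypropan-2-yl)oxolan-2-one | CC(C)(O)[C@H]1CCC(=O)O1 | intermediate
4 | (5R)-5,6-dihydroxy-6-methylheptan-2-one (present as its lithium alkoxide) | CC(=O)CC[C@@H](O)C(C)(C)O | intermediate
5 | (3RS,6R)-3,7-dimethyloct-1-yne-3,6,7-triol | C#CC(C)(O)CC[C@@H](O)C(C)(C)O | intermediate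
6 | (3RS)-3-methyl-5-[(4R)-2,2,5,5-tetramethyl-1,3-dioxolan-4-yl]pent-1-yn-3-ol (acetonide ynol) | C#CC(C)(O)CC[C@H]1OC(C)(C)OC1(C)C | intermediate
7 | (4R)-2,2,5,5-tetramethyl-4-[3-methyl-3-(prop-1-en-2-yloxy)pent-4-yn-1-yl]-1,3-dioxolane (propargyl isopropenyl ether) | C#CC(C)(OC(C)=C)CC[C@H]1OC(C)(C)OC1(C)C | intermediate
8 | 6-methyl-8-[(4R)-2,2,5,5-tetramethyl-1,3-dioxolan-4-yl]octa-4,5-dien-2-one (allenyl ketone) | CC(=O)CC=C=C(C)CC[C@H]1OC(C)(C)OC1(C)C | intermediate
9 | (3E,5E)-6-methyl-8-[(4R)-2,2,5,5-tetramethyl-1,3-dioxolan-4-yl]octa-3,5-dien-2-one | CC(=O)/C=C/C=C(\C)CC[C@H]1OC(C)(C)OC1(C)C | intermediate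
10 | (3RS,4E,6E)-3,7-dimethyl-9-[(4R)-2,2,5,5-tetramethyl-1,3-dioxolan-4-yl]nona-1,4,6-trien-3-ol | C=CC(C)(O)/C=C/C=C(\C)CC[C@H]1OC(C)(C)OC1(C)C | intermediate
11 | [(2E,4E,6E)-3,7-dimethyl-9-[(4R)-2,2,5,5-tetramethyl-1,3-dioxolan-4-yl]nona-2,4,6-trien-1-yl]triphenylphosphonium bromide | [Br-].c1ccccc1[P+](c1ccccc1)(c1ccccc1)C/C=C(C)/C=C/C=C(\C)CC[C@H]1OC(C)(C)OC1(C)C | intermediate
12 | [(2E,4E,6E,10R)-10,11-dihydroxy-3,7,11-trimethyldodeca-2,4,6-trien-1-yl]triphenylphosphonium bromide | [Br-].c1ccccc1[P+](c1ccccc1)(c1ccccc1)C/C=C(C)/C=C/C=C(\C)CC[C@@H](O)C(C)(C)O | intermediate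
13 | (R)-α-ionone, (3E)-4-[(1R)-2,6,6-trimethylcyclohex-2-en-1-yl]but-3-en-2-one | CC1=CCCC(C)(C)[C@H]1/C=C/C(C)=O | starting material
14 | (3RS,4E)-3-methyl-5-[(1R)-2,6,6-trimethylcyclohex-2-en-1-yl]penta-1,4-dien-3-ol | CC1=CCCC(C)(C)[C@H]1/C=C/C(C)(O)C=C | intermediate
15 | [(2E,4E)-3-methyl-5-[(1R)-2,6,6-trimethylcyclohex-2-en-1-yl]penta-2,4-dien-1-yl]triphenylphosphonium bromide | [Br-].CC1=CCCC(C)(C)[C@H]1/C=C/C(C)=C/C[P+](c1ccccc1)(c1ccccc1)c1ccccc1 | intermediate
16 | (2E,4E,6E)-2,7-dimethylocta-2,4,6-trienedial | O=C/C(C)=C/C=C/C=C(C)/C=O | starting material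
17 | (2E,4E,6E,8E,10E,12E)-2,7,11-trimethyl-13-[(1R)-2,6,6-trimethylcyclohex-2-en-1-yl]trideca-2,4,6,8,10,12-hexaenal, (6R)-12'-apo-ε-caroten-12'-al | CC1=CCCC(C)(C)[C@H]1/C=C/C(C)=C/C=C/C(C)=C/C=C/C=C(C)/C=O | intermediate
18 | (2'R,6R)-1',2'-dihydro-ε,ψ-carotene-1',2'-diol | CC1=CCCC(C)(C)[C@H]1/C=C/C(C)=C/C=C/C(C)=C/C=C/C=C(C)/C=C/C=C(C)/C=C/C=C(\C)CC[C@@H](O)C(C)(C)O | intermediate
19 | (2'R,6R)-1'-hydroxy-1',2'-dihydro-ε,ψ-caroten-2'-yl methanesulfonate | CC1=CCCC(C)(C)[C@H]1/C=C/C(C)=C/C=C/C(C)=C/C=C/C=C(C)/C=C/C=C(C)/C=C/C=C(\C)CC[C@@H](OS(C)(=O)=O)C(C)(C)O | intermediate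
20 | (2'S,6R)-1',2'-epoxy-1',2'-dihydro-ε,ψ-carotene | CC1=CCCC(C)(C)[C@H]1/C=C/C(C)=C/C=C/C(C)=C/C=C/C=C(C)/C=C/C=C(C)/C=C/C=C(\C)CC[C@@H]1OC1(C)C | target

## Step count and risks

Total step count: 11. Longest linear sequence: 8 steps (steps 1–6, 10, 11).

**Step 4 (most likely to fail).** The Claisen itself is reliable, but the allene → dienone isomerisation gives both 5E and 5Z isomers, and a 5'Z unit cannot be corrected later by thermal or iodine equilibration. The step also demands that the acetonide and the tertiary propargylic alcohol survive acid at 100 °C. The fallback sets out from 3 and comes back at 9. iBu2AlH (CH2Cl2, −78 °C) reduces 3 to the lactol (5R)-5-(2-hydroxypropan-2-yl)oxolan-2-ol F4. Dimethyl (1-diazo-2-oxopropyl)phosphonate with K2CO3 in MeOH homologates it to (3R)-2-methylhept-6-yne-2,3-diol F5. 2,2-Dimethoxypropane with PPTS gives (4R)-4-(but-3-yn-1-yl)-2,2,5,5-tetramethyl-1,3-dioxolane F6. Negishi syn-carboalumination (Me3Al, Cp2ZrCl2, CH2Cl2, 0 °C → rt) followed by I2 (THF, −30 °C) gives the geometrically pure vinyl iodide (4R)-4-[(3E)-4-iodo-3-methylbut-3-en-1-yl]-2,2,5,5-tetramethyl-1,3-dioxolane F7. A Heck coupling with but-3-en-2-one (Pd(OAc)2, K2CO3, Bu4NCl, DMF, rt) then delivers 9 as the single 3E,5E isomer.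

**Step 3.** The one-pot MeLi/acetylide sequence can over-add MeLi or stall at the hemiketalate, and the triol is hard to extract. The fallback sets out from 3 and comes back at 6. MeNH(OMe)·HCl with Me3Al (CH2Cl2, 0 °C → rt) opens the lactone to the Weinreb amide (4R)-4,5-dihydroxy-N-methoxy-N,5-dimethylhexanamide F1. 2,2-Dimethoxypropane with PPTS gives N-methoxy-N-methyl-3-[(4R)-2,2,5,5-tetramethyl-1,3-dioxolan-4-yl]propanamide F2. MeMgBr (THF, 0 °C) gives the stable ketone 4-[(4R)-2,2,5,5-tetramethyl-1,3-dioxolan-4-yl]butan-2-one F3. HC≡CMgBr then gives 6, which is isolated and taken into step 4 with less 2-methoxypropene.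

**Step 6.** The acid used for salt formation and acetal hydrolysis could scramble the 5'E geometry through the delocalised cation, or let a freed hydroxyl cyclise onto it. The fallback sets out from 10 and comes back at 18. The reaction is stopped after the CH2Cl2 stage and 11 is isolated. Wittig reaction of 11 with 17 (NaOMe, MeOH–CH2Cl2, then reflux in EtOAc) gives (2'R,6R)-1',2'-dihydro-ε,ψ-carotene-1',2'-diol acetonide F8. Mild transketalisation (PPTS, MeOH–THF, 40 °C, dark) then releases 18.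

## Further compounds

F1 | step 3 | (4R)-4,5-dihydroxy-N-methoxy-N,5-dimethylhexanamide | CON(C)C(=O)CC[C@@H](O)C(C)(C)O
F2 | step 3 | N-methoxy-N-methyl-3-[(4R)-2,2,5,5-tetramethyl-1,3-dioxolan-4-yl]propanamide | CON(C)C(=O)CC[C@H]1OC(C)(C)OC1(C)C
F3 | step 3 | 4-[(4R)-2,2,5,5-tetramethyl-1,3-dioxolan-4-yl]butan-2-one | CC(=O)CC[C@H]1OC(C)(C)OC1(C)C
F4 | step 4 | (5R)-5-(2-hydroxypropan-2-yl)oxolan-2-ol | CC(C)(O)[C@H]1CCC(O)O1
F5 | step 4 | (3R)-2-methylhept-6-yne-2,3-diol | C#CCC[C@@H](O)C(C)(C)O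
F6 | step 4 | (4R)-4-(but-3-yn-1-yl)-2,2,5,5-tetramethyl-1,3-dioxolane | C#CCC[C@H]1OC(C)(C)OC1(C)C
F7 | step 4 | (4R)-4-[(3E)-4-iodo-3-methylbut-3-en-1-yl]-2,2,5,5-tetramethyl-1,3-dioxolane | I/C=C(\C)CC[C@H]1OC(C)(C)OC1(C)C
F8 | step 6 | (2'R,6R)-1',2'-dihydro-ε,ψ-carotene-1',2'-diol acetonide | CC1=CCCC(C)(C)[C@H]1/C=C/C(C)=C/C=C/C(C)=C/C=C/C=C(C)/C=C/C=C(C)/C=C/C=C(\C)CC[C@H]2OC(C)(C)OC2(C)C
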